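Monday's flask is the one I have to foresee: incoming ligand goes in by portions to starting complex, and three exchanges follow one another, each freeing leaving ligand.

| setting | south-east | east | Monday's | Thursday's |
|---|---|---|---|---|
| starting complex | 0.30 M | 0.30 M | 0.30 M | 0.30 M |
| incoming ligand | 1.3 equiv (in portions, 3) | 2.1 equiv (in portions, 3) | 1.00 equiv (in portions, 3) | 1.50 equiv (in portions, 3) |
| leaving ligand | 2 equiv | 2 equiv | 2.00 equiv | 2.00 equiv |
| remark | run made earlier; portions every 40 s | run made earlier; portions every 40 s | the portions of incoming ligand follow each other after 40 s, the first at the start | the portions of incoming ligand follow each other after 40 s, the first at the start |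
| time |  |  | 10 min | 10 min |

| run | time / min | complex with two exchanged / % | complex with one exchanged / % |
|---|---|---|---|
| south-east | 0.417 | 0 | 15 |
| south-east | 1.00 | 4 | 27 |
| south-east | 2.00 | 14 | 38 |
| south-east | 5.00 | 16 | 28 |
| east | 0.667 | 3 | 27 |
| east | 2.00 | 18 | 36 |
| east | 3.00 | 14 | 26 |
| east | 5.00 | 13 | 16 |

(each reading ± 1.5 percentage points)

- which of these holds the largest part of the starting complex at the end of Monday's (complex with two exchanged / starting complex / complex with one exchanged / complex with three exchanged)
- which of these holds the largest part of the starting complex at the end of Thursday's (complex with two exchanged / starting complex / complex with one exchanged / complex with three exchanged)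
- amount of complex with two exchanged at the end of Monday's, in percent of the starting complex charged



I build the flask one step at a time. Let a, b and c be the complexes with one, two and three exchanged, and x the incoming ligand charged, all as shares of the starting complex.

The first step by itself can take a up to the smaller of x and the whole charge of starting complex, and a then does not fall, but the south-east run reads a at 38% after 2.00 min and at 28% after 5.00 min, so a is also consumed. With the second step added, I carry the line through the south-east and east readings of a at that time down to Monday's charge, which gives 32.5%. I keep b at the south-east 16%.

The third step is never read, so I assume incoming ligand is used up and count ligands: c is x less a less two b, over 3, which gives 11.8%. Putting these back, 39.7% is the remainder, the share of the charged complex that a, b and c do not hold. The runs never read it. Taken as starting complex, it leads Monday's. The same reckoning for Thursday's gives a at 25.0%, c at 31.0% and a remainder of 28.0%, so c leads Thursday's.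

The forecast names starting complex for Monday's and complex with three exchanged for Thursday's, and it sets b lower than I do, at 12%: “so starting complex leads on Monday”.

    complex with two exchanged + incoming ligand → leaving ligand + complex with three exchanged (k = 0.0890 M⁻¹ s⁻¹)
    starting complex + incoming ligand → leaving ligand + complex with one exchanged (k = 0.0750 M⁻¹ s⁻¹)
    2 starting complex → homo dimer (k = 0.0110 M⁻¹ s⁻¹)
    complex with one exchanged + incoming ligand → leaving ligand + complex with two exchanged (k = 0.0440 M⁻¹ s⁻¹)

Monday's ends with complex with one exchanged ahead at 32.2%, b at 13.3%, and Thursday's with complex with three exchanged. Incoming ligand, the limiting reagent, is down to 0.232% of its charge in Monday's. Monday's remainder, which I put at 39.7%, stands at 40.9%, split into 8.67% starting complex and 32.2% homo dimer, each homo dimer counted as two. The neighbour with 0.400 equiv ends with a at 25.1% and b at 4.96%, so its remainder is 68.3%, larger than Monday's, and it holds 15.2% starting complex and 53.2% homo dimer.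

All runs were computed on assumed constants.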